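**Retrosynthetic overview**
1. Numbering: ring A is the cyclohex-2-enone C1(=O)–C2=C3–C4–C5(OH)–C6; the side chain on C5 is C1'H2–C2'(=O)–C3'H2…(Z)-C10'=C11'…C19'. Ring A is closed last, at C2=C3, by ring-closing metathesis of an allyl group (C4, C3) with a vinyl ketone (C1, C2); the final step is Si–O cleavage.
2. Key disconnection C2'–C3': the C3'–C19' unit is the radical left when oleic acid loses CO2, and C2' is an acyl carbon.
3. Enabling feature: C5 carries two CH2–C(=O) arms, C6–C1 inside ring A and C1'–C2' in the chain (a hidden 3-oxyglutaric acid). Joining C1 and C2' through one oxygen gives a six-membered oxane-2,6-dione ring that is not in the target and in which C5 is only prochiral.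
4. Key step: enantioselective nickel-catalysed reductive opening of that anhydride by the oleic-acid-derived radical (two acid derivatives, both electrophiles). It forms C2'–C3', sets C5 and frees C1 as CO2H for ring A.
5. Ring order: temporary oxane-2,6-dione ring (closed in step 4, opened in step 6), then ring A (step 8). The anhydride comes from dimethyl 3-oxopentanedioate and allyl bromide.

Key step: step 6

Remark: the sense of induction of the chiral nickel catalyst on this new anhydride cannot be derived from precedent; the ligand enantiomer that leads to the drawn configuration is to be assigned from the first run.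

**Route**

Step 1
Reactants: 1 dimethyl 3-oxopentanedioate; 2 allyl bromide
Product: 4 dimethyl 3-hydroxy-3-(prop-2-en-1-yl)pentanedioate, via allylzinc bromide 3 (not isolated)
Conditions: Zn powder, THF/sat. aq. NH4Cl, 0 °C to rt
Reagents that add atoms: none
Why: Zinc-mediated Barbier allylation, in which allylzinc bromide forms on the metal and adds to the ketone of the β-keto diester faster than it is protonated in the aqueous medium, and because the two ester arms stay identical the new carbinol carbon is not yet a stereocenter.

Step 2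
Reactants: 4 dimethyl 3-hydroxy-3-(prop-2-en-1-yl)pentanedioate
Product: 5 dimethyl 3-(prop-2-en-1-yl)-3-[(triethylsilyl)oxy]pentanedioate
Conditions: Et3SiOTf, 2,6-lutidine, CH2Cl2, −78 to 0 °C
Reagents that add atoms: triethylsilyl trifluoromethanesulfonate, CC[Si](CC)(CC)OS(=O)(=O)C(F)(F)F
Why: Silylation of a hindered tertiary alcohol with a silyl triflate and 2,6-lutidine, giving a triethylsilyl ether that blocks β-elimination in the following steps and can be removed at the end with buffered fluoride.

Step 3
Reactants: 5 dimethyl 3-(prop-2-en-1-yl)-3-[(triethylsilyl)oxy]pentanedioate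
Product: 6 3-(prop-2-en-1-yl)-3-[(triethylsilyl)oxy]pentanedioic acid
Conditions: LiOH·H2O, THF/MeOH/H2O, 0 °C to rt; then cold 1 M HCl to pH 3
Reagents that add atoms: lithium hydroxide, [Li+].[OH-]
Why: Saponification of two unhindered methyl esters with aqueous LiOH, which a tertiary triethylsilyl ether should survive when the acidification is kept cold and brief.

Step 4
Reactants: 6 3-(prop-2-en-1-yl)-3-[(triethylsilyl)oxy]pentanedioic acid
Product: 7 4-(prop-2-en-1-yl)-4-[(triethylsilyl)oxy]oxane-2,6-dione (the cyclic anhydride, achiral, mirror plane through C4 and the ring oxygen)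
Conditions: DCC, CH2Cl2, 0 °C to rt; filtration
Reagents that add atoms: none
Why: Carbodiimide-mediated cyclodehydration, in which the O-acylisourea of one carboxyl group is attacked by the other (6-exo-trig, helped by the geminal disubstitution) under neutral conditions, so that the β-silyloxy group is not eliminated.

Step 5
Reactants: 8 oleic acid; 9 N-hydroxyphthalimide
Product: 10 1,3-dioxoisoindolin-2-yl (9Z)-octadec-9-enoate
Conditions: N,N'-diisopropylcarbodiimide, DMAP (cat.), CH2Cl2, rt
Reagents that add atoms: none
Why: Steglich-type esterification with N-hydroxyphthalimide gives the redox-active ester and leaves the (Z)-olefin of oleic acid unchanged.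

Step 6
Reactants: 7 4-(prop-2-en-1-yl)-4-[(triethylsilyl)oxy]oxane-2,6-dione; 10 1,3-dioxoisoindolin-2-yl (9Z)-octadec-9-enoate
Product: 11 (3R,13Z)-5-oxo-3-(prop-2-en-1-yl)-3-[(triethylsilyl)oxy]docos-13-enoic acid
Conditions: NiBr2(dme) (10 mol %), 2,2'-(propane-2,2-diyl)bis(4-phenyl-4,5-dihydro-1,3-oxazole) (12 mol %) as the single enantiomer that gives 11, Zn powder, DMA/THF, 0 °C, slow addition of 10; then cold 0.5 M HCl
Reagents that add atoms: none
Why: Proposed new method: zerovalent nickel bearing the chiral bis(oxazoline) inserts into one of the two enantiotopic acyl C–O bonds of 7 to give a seven-membered acyl carboxylate chelate of divalent nickel, while single-electron reduction of 10 (by monovalent nickel or zinc) releases CO2, phthalimide anion and the primary (Z)-heptadec-8-enyl radical, which is captured at nickel and leaves trivalent nickel by C(sp3)–C(acyl) reductive elimination before zinc returns the catalyst to the zerovalent state. The closest known reaction types are the nickel-catalysed decarboxylative cross-electrophile ketone synthesis from N-acyloxyphthalimides and activated acyl donors, the nickel-catalysed reductive coupling of alkyl halides with anhydrides, and the enantioselective nickel- or rhodium-catalysed desymmetrising alkylation of cyclic meso-anhydrides with benzyl radicals or alkylzinc reagents; new is their combination on a glutaric anhydride whose prochiral carbon is quaternary. No ring is closed, and the temporary oxane-2,6-dione ring, which is not in the target, is opened. The stereocenter (C3 of 11, C5 of the target) is set by the chiral ligand on nickel, and the substrate should help because the half-chair anhydride is expected to hold the allyl group equatorial and the silyloxy group axial, so that one ring face is shielded and the ligand has to choose only between the two carbonyl groups on the open face. The step needs cross-coupling over homo-coupling, which the different activation modes of the two electrophiles should secure (two-electron insertion into the anhydride, one-electron reduction of the ester), and mono-acylation, which is secured because the product is a carboxylate that cannot add to nickel again. The allyl group should not insert into the acyl–nickel bond because the chelated square-planar intermediate has no free cis site, and the remote (Z)-olefin is out of reach of the radical.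

Step 7
Reactants: 11 (3R,13Z)-5-oxo-3-(prop-2-en-1-yl)-3-[(triethylsilyl)oxy]docos-13-enoic acid; 12 tributyl(vinyl)stannane
Product: 14 (5R,15Z)-5-(prop-2-en-1-yl)-5-[(triethylsilyl)oxy]tetracosa-1,15-diene-3,7-dione, via acid chloride 13 (not isolated)
Conditions: 1-chloro-N,N,2-trimethylprop-1-en-1-amine, CH2Cl2, 0 °C to rt; then 12, Pd2(dba)3 (2.5 mol %), P(2-furyl)3, BHT (trace), THF, rt to 40 °C
Reagents that add atoms: none
Why: The α-chloroenamine makes the acid chloride without releasing HCl, and the Stille ketone synthesis (oxidative addition to zerovalent palladium, vinyl transfer from tin, reductive elimination) then gives the vinyl ketone while leaving alone the dialkyl ketone that a magnesium or lithium reagent would attack; the quaternary stereocenter is not touched.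

Step 8
Reactants: 14 (5R,15Z)-5-(prop-2-en-1-yl)-5-[(triethylsilyl)oxy]tetracosa-1,15-diene-3,7-dione
Product: 15 (5R)-5-[(10Z)-2-oxononadec-10-en-1-yl]-5-[(triethylsilyl)oxy]cyclohex-2-en-1-one
Conditions: second-generation Hoveyda–Grubbs catalyst RuCl2(H2IMes)(=CH-C6H4-2-OiPr) (5 mol %), 1,4-benzoquinone (10 mol %), CH2Cl2 (2 mM), 40 °C, argon sparge
Reagents that add atoms: none
Why: Ring-closing metathesis, in which the ruthenium carbene loads onto the allyl terminus and closes onto the vinyl ketone to give the six-membered enone of ring A with loss of ethene, while high dilution, a short reaction time and the benzoquinone additive should keep the remote internal (Z)-olefin out of cross-metathesis and isomerisation.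

Step 9
Reactants: 15 (5R)-5-[(10Z)-2-oxononadec-10-en-1-yl]-5-[(triethylsilyl)oxy]cyclohex-2-en-1-one
Product: 16 (5R)-5-hydroxy-5-[(10Z)-2-oxononadec-10-en-1-yl]cyclohex-2-en-1-one
Conditions: HF·pyridine, pyridine, THF, 0 °C to rt; pH 7 phosphate buffer
Reagents that add atoms: none
Why: Fluoride-driven Si–O cleavage with pyridine-buffered HF·pyridine is close to neutral, so the tertiary β-hydroxy ketone should be released without retro-aldol cleavage or dehydration towards the 3-alkylphenol, and the quaternary stereocenter cannot epimerise.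

**Compound list**
1 | dimethyl 3-oxopentanedioate | COC(=O)CC(=O)CC(=O)OC | starting material
2 | allyl bromide (3-bromoprop-1-ene) | C=CCBr | starting material
3 | allylzinc bromide | C=CC[Zn]Br | intermediate
4 | dimethyl 3-hydroxy-3-(prop-2-en-1-yl)pentanedioate | COC(=O)CC(O)(CC=C)CC(=O)OC | intermediate
5 | dimethyl 3-(prop-2-en-1-yl)-3-[(triethylsilyl)oxy]pentanedioate | COC(=O)CC(CC=C)(O[Si](CC)(CC)CC)CC(=O)OC | intermediate
6 | 3-(prop-2-en-1-yl)-3-[(triethylsilyl)oxy]pentanedioic acid | OC(=O)CC(CC=C)(O[Si](CC)(CC)CC)CC(=O)O | intermediate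
7 | 4-(prop-2-en-1-yl)-4-[(triethylsilyl)oxy]oxane-2,6-dione | C=CCC1(O[Si](CC)(CC)CC)CC(=O)OC(=O)C1 | intermediate
8 | oleic acid, (9Z)-octadec-9-enoic acid | CCCCCCCC/C=C\CCCCCCCC(=O)O | starting material
9 | N-hydroxyphthalimide | O=C1c2ccccc2C(=O)N1O | starting material
10 | 1,3-dioxoisoindolin-2-yl (9Z)-octadec-9-enoate | CCCCCCCC/C=C\CCCCCCCC(=O)ON1C(=O)c2ccccc2C1=O | intermediate
11 | (3R,13Z)-5-oxo-3-(prop-2-en-1-yl)-3-[(triethylsilyl)oxy]docos-13-enoic acid | CCCCCCCC/C=C\CCCCCCCC(=O)C[C@](CC(=O)O)(O[Si](CC)(CC)CC)CC=C | intermediate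
12 | tributyl(vinyl)stannane | C=C[Sn](CCCC)(CCCC)CCCC | starting material
13 | (3R,13Z)-5-oxo-3-(prop-2-en-1-yl)-3-[(triethylsilyl)oxy]docos-13-enoyl chloride | CCCCCCCC/C=C\CCCCCCCC(=O)C[C@](CC(=O)Cl)(O[Si](CC)(CC)CC)CC=C | intermediate
14 | (5R,15Z)-5-(prop-2-en-1-yl)-5-[(triethylsilyl)oxy]tetracosa-1,15-diene-3,7-dione | CCCCCCCC/C=C\CCCCCCCC(=O)C[C@](CC(=O)C=C)(O[Si](CC)(CC)CC)CC=C | intermediate
15 | (5R)-5-[(10Z)-2-oxononadec-10-en-1-yl]-5-[(triethylsilyl)oxy]cyclohex-2-en-1-one | CCCCCCCC/C=C\CCCCCCCC(=O)C[C@]1(O[Si](CC)(CC)CC)CC=CC(=O)C1 | intermediate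
16 | (5R)-5-hydroxy-5-[(10Z)-2-oxononadec-10-en-1-yl]cyclohex-2-en-1-one | CCCCCCCC/C=C\CCCCCCCC(=O)C[C@]1(O)CC=CC(=O)C1 | target

**Step count and risks**
Total steps: 9. Longest linear sequence: 8 (steps 1–4 and 6–9); step 5 is the one-step side branch.

Steps most likely to fail:

1. Step 6 (proposed new method). What may go wrong: the catalyst may discriminate poorly between the two enantiotopic carbonyl groups, because the two half-chair conformers of the 4,4-disubstituted anhydride lead to opposite senses. Racemic background opening of the anhydride by phthalimide anion or halide and dimerisation of the alkyl radical are further risks. Fallback with known chemistry, setting out from 7: alcoholysis with methanol under a bifunctional cinchona-alkaloid thiourea catalyst (MTBE, low temperature) should give (3R)-5-methoxy-5-oxo-3-(prop-2-en-1-yl)-3-[(triethylsilyl)oxy]pentanoic acid F1. Activation with 2,2'-dipyridyl disulfide and PPh3 gives the S-(pyridin-2-yl) thioester, methyl (3S)-5-oxo-3-(prop-2-en-1-yl)-5-(pyridin-2-ylsulfanyl)-3-[(triethylsilyl)oxy]pentanoate F2. The known nickel-catalysed decarboxylative cross-electrophile coupling of such thioesters with N-acyloxyphthalimides (NiBr2(dme), 4,4'-di-tert-butyl-2,2'-bipyridine, Zn, DMA) joins F2 with 10 to methyl (3R,13Z)-5-oxo-3-(prop-2-en-1-yl)-3-[(triethylsilyl)oxy]docos-13-enoate F3. Neutral ester cleavage with Me3SnOH (1,2-dichloroethane, 70 °C) comes back to the route at 11.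

2. Step 7. What may go wrong: the activated acid may cyclise onto the δ-ketone (enol lactone formation), the acyl palladium intermediate may insert into the pendant allyl group (5-exo), and the vinyl ketone may polymerise. Fallback through the aldehyde oxidation level, setting out from 11: EtSH, EDC·HCl and DMAP give S-ethyl (3R,13Z)-5-oxo-3-(prop-2-en-1-yl)-3-[(triethylsilyl)oxy]docos-13-enethioate F4. Fukuyama reduction (Et3SiH, Pd/C, acetone) gives (3S,13Z)-5-oxo-3-(prop-2-en-1-yl)-3-[(triethylsilyl)oxy]docos-13-enal F5. An aldehyde-selective Nozaki–Hiyama–Kishi vinylation (vinyl bromide, CrCl2, NiCl2 cat., DMF) gives (5S,15Z)-3-hydroxy-5-(prop-2-en-1-yl)-5-[(triethylsilyl)oxy]tetracosa-1,15-dien-7-one F6 as a mixture of C3 epimers. Dess–Martin oxidation comes back to the route at 14.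

3. Step 8. What may go wrong: the ruthenium carbene, or the methylidene formed from released ethene, may engage the internal (Z)-olefin (cross-metathesis, ethenolysis, Z/E scrambling) while closure onto the electron-poor vinyl ketone is slow. Fallback at another oxidation level, setting out from 14: Luche reduction (NaBH4, CeCl3·7H2O, MeOH, −40 °C) of both ketones gives (5R,15Z)-5-(prop-2-en-1-yl)-5-[(triethylsilyl)oxy]tetracosa-1,15-diene-3,7-diol F7 as a mixture of carbinol epimers. Its two electron-rich terminal olefins should close at room temperature with the less active first-generation Grubbs catalyst RuCl2(=CHPh)(PCy3)2 (CH2Cl2, 2 mM) to (5R)-5-[(10Z)-2-hydroxynonadec-10-en-1-yl]-5-[(triethylsilyl)oxy]cyclohex-2-en-1-ol F8. Dess–Martin oxidation of both secondary alcohols (NaHCO3 buffer) comes back to the route at 15.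

**Further compounds**
F1 | step 6 | (3R)-5-methoxy-5-oxo-3-(prop-2-en-1-yl)-3-[(triethylsilyl)oxy]pentanoic acid | OC(=O)C[C@](CC(=O)OC)(O[Si](CC)(CC)CC)CC=C
F2 | step 6 | methyl (3S)-5-oxo-3-(prop-2-en-1-yl)-5-(pyridin-2-ylsulfanyl)-3-[(triethylsilyl)oxy]pentanoate | O=C(Sc1ccccn1)C[C@](CC(=O)OC)(O[Si](CC)(CC)CC)CC=C
F3 | step 6 | methyl (3R,13Z)-5-oxo-3-(prop-2-en-1-yl)-3-[(triethylsilyl)oxy]docos-13-enoate | CCCCCCCC/C=C\CCCCCCCC(=O)C[C@](CC(=O)OC)(O[Si](CC)(CC)CC)CC=C
F4 | step 7 | S-ethyl (3R,13Z)-5-oxo-3-(prop-2-en-1-yl)-3-[(triethylsilyl)oxy]docos-13-enethioate | CCCCCCCC/C=C\CCCCCCCC(=O)C[C@](CC(=O)SCC)(O[Si](CC)(CC)CC)CC=C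
F5 | step 7 | (3S,13Z)-5-oxo-3-(prop-2-en-1-yl)-3-[(triethylsilyl)oxy]docos-13-enal | CCCCCCCC/C=C\CCCCCCCC(=O)C[C@](CC=O)(O[Si](CC)(CC)CC)CC=C
F6 | step 7 | (5S,15Z)-3-hydroxy-5-(prop-2-en-1-yl)-5-[(triethylsilyl)oxy]tetracosa-1,15-dien-7-one (C3 epimers) | CCCCCCCC/C=C\CCCCCCCC(=O)C[C@](CC(O)C=C)(O[Si](CC)(CC)CC)CC=C
F7 | step 8 | (5R,15Z)-5-(prop-2-en-1-yl)-5-[(triethylsilyl)oxy]tetracosa-1,15-diene-3,7-diol (carbinol epimers) | CCCCCCCC/C=C\CCCCCCCC(O)C[C@](CC(O)C=C)(O[Si](CC)(CC)CC)CC=C
F8 | step 8 | (5R)-5-[(10Z)-2-hydroxynonadec-10-en-1-yl]-5-[(triethylsilyl)oxy]cyclohex-2-en-1-ol (carbinol epimers) | CCCCCCCC/C=C\CCCCCCCC(O)C[C@]1(O[Si](CC)(CC)CC)CC=CC(O)C1
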